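If open intermediate and second intermediate simply joined to give target, and target then stayed as it was, the share asked for would be 100 per cent in each flask, so I built the flask up from there to see what lowers it.

the same everywhere: partner 0.264 M
- eta: starting material 0.22 M; protic impurity 0.33 M; temperature 48 °C; run made earlier
- epsilon: starting material 0.49 M; protic impurity 0.33 M; temperature 64 °C; run made earlier
- autumn: starting material 0.33 M; protic impurity 0.330 M; temperature 70 °C; time 2.5 h
- midnight: starting material 0.33 M; protic impurity 0.330 M; temperature 40 °C; time 2.5 h
- winter: starting material 0.33 M; protic impurity 0.330 M; at 70 °C until 80 min, from then on at 40 °C; time 2.5 h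

| run | time / h | target / % | isomer of the product / % |
|---|---|---|---|
| eta | 0.500 | 0 | 0 |
| eta | 1.33 | 1.3 | 0 |
| eta | 2.50 | 3.1 | 0.2 |
| eta | 4.00 | 2.4 | 1.1 |
| eta | 6.00 | 3.8 | 1.1 |
| eta | 8.00 | 3.8 | 0.7 |
| epsilon | 0.250 | 1.8 | 0 |
| epsilon | 0.333 | 2.7 | 0 |
| epsilon | 0.500 | 3.7 | 0.3 |
| epsilon | 0.833 | 6.8 | 0.5 |
| epsilon | 1.33 | 9.5 | 1.3 |
| epsilon | 2.00 | 10.7 | 2.1 |
| epsilon | 3.00 | 13.0 | 2.7 |

(scatter of a reading: 0.5 percentage points)

- the flask with the highest share of target in all that became target or isomer of the product ("all alike" if they lie within 1.5 percentage points) (autumn / midnight / winter / all alike)
- share of target in all that became target or isomer of the product, autumn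
- share of target in all that became target or isomer of the product, midnight
- share of target in all that became target or isomer of the product, winter

- what may be going on: starting material -> open intermediate; partner -> second intermediate; open intermediate + second intermediate -> target; 2 second intermediate -> homo product; target <-> isomer of the product; starting material + protic impurity -> quenched substrate

The next process I added was target going over to its isomer and back. I wrote r for isomer over target, which makes the share 1/(1 + r). In a flask held at one temperature, r climbs from zero towards a standing ratio that belongs to that temperature: a flask stopped on the climb is under kinetic control, and one at the standing ratio is under thermodynamic control. In the epsilon run at 64 °C, r read 0.196 at 2.00 h and barely moved after that, so I took as the standing ratio the isomer over target at its last reading, 0.208. In the eta run at 48 °C, the readings from 4.00 h on gave together 0.290, higher than in the hotter run. With a scatter of 0.5 percentage points on such small readings that gap is thin, but I read it as a standing ratio that falls with heat.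

The remaining steps, the quenching of starting material and the pairing of second intermediate to homo product, have neither target nor isomer of the product among their reactants or products. In my reckoning they changed how much target formed and left r alone.

So I expected autumn, hotter than epsilon, to give at least 82.8%. The eta run still read r = 0.0645 at 2.50 h, a share of 93.9% as read, and midnight is colder, so I expected more than that there. Winter, cooled towards a higher standing ratio, I expected to fall below autumn.

The forecast named midnight and gave 81% for autumn, 94% for midnight and 84% for winter, holding that “the equilibrium isomer fraction is about 20% with little temperature dependence”. It put autumn below my figure and winter above autumn, and there we differed.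

    starting material → open intermediate (k = 0.310 h⁻¹, Ea = 102 kJ mol⁻¹)
    partner → second intermediate (k = 0.260 h⁻¹, Ea = 105 kJ mol⁻¹)
    open intermediate + second intermediate → target (k = 0.290 M⁻¹ h⁻¹, Ea = 80.0 kJ mol⁻¹)
    2 second intermediate → homo product (k = 0.440 M⁻¹ h⁻¹, Ea = 73.0 kJ mol⁻¹)
    target ⇌ isomer of the product (K = 2.20, k = 0.0350 h⁻¹, Ea = 97.0 kJ mol⁻¹, ΔH = −90.0 kJ mol⁻¹)
    starting material + protic impurity → quenched substrate (k = 13.0 M⁻¹ h⁻¹, Ea = 75.0 kJ mol⁻¹)
    (constants at 40 °C)

Midnight gave 97.2%, autumn 90.4% and winter 87.5%. Autumn's r was 0.106 at 2.50 h, below the epsilon reading, and its share held over ten times the time. Winter had starting material at 0% and partner at 0% at the change; from then to 2.50 h, target went from 10.0% to 9.88% and isomer from 1.03% to 1.42%, lifting r from 0.103 to 0.144. By 25.0 h winter's r stood at 0.900, well above the epsilon reading, a share of 52.6%.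

The runs stem from a simulated flask on assumed constants.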